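Slowness is the measure here: the flasks differ in temperature, and the question is how much of the slow chain from solid to target fits into the same window.

common to all: solid substrate 5.0 mM; time 2.5 min
- Monday's: temperature 5 °C
- Thursday's: temperature −35 °C
- Friday's: temperature 25 °C
- Sunday's: temperature −15 °C

    starting material → intermediate A (k1 = 0.24 /s, Ea1 = 77.0 kJ/mol)
    intermediate A → intermediate B (k2 = 0.068 /s, Ea2 = 87.0 kJ/mol)
    intermediate B → intermediate C (k3 = 0.012 /s, Ea3 = 82.0 kJ/mol)
    intermediate C → target (k4 = 0.022 /s, Ea4 = 74.0 kJ/mol)
    target → over-reaction product (k5 = 0.016 /s, Ea5 = 81.0 kJ/mol)
    solid substrate ⇌ starting material, rate k6*(cs6 - [starting material]) while solid is left; crystals form when [starting material] > cs6 (cs6 = 5.0 mM, k6 = 0.0099 /s)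
    (constants at 25 °C)

- as a solid, counted per litre of solution: solid substrate
- the constants hold at 25 °C; other temperatures follow from the activation energies
- at the start none of the solid substrate is in solution
- what has only dissolved of solid substrate counts as not reacted

1. which flask leads in amount of target, in percent of the solid substrate charged ("all alike" within 1.5 percentage points) (Monday's / Thursday's / Friday's / Sunday's / all alike)
2. how much target is there at the end, in percent of the solid substrate charged: Monday's
3. how much target is there at the end, in percent of the solid substrate charged: Thursday's
4. how much target is there at the end, in percent of the solid substrate charged: Friday's
5. how much target is there at the end, in percent of the solid substrate charged: Sunday's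

Friday's flask runs at the given constants, so its ladder of lifetimes, each the reciprocal of a constant, can be read straight off. Starting material lasts 4.17 s and intermediate A 14.7 s, so on Friday's both stay thin while the solid feeds them. Intermediate C lasts 45.5 s and target 62.5 s, which is shorter than the 83.3 s of intermediate B. Intermediate B thus has the longest lifetime of the chemical rungs, but by a factor of just 1.33 over target and 1.83 over intermediate C, so no one step can be called rate-limiting here; intermediate B should pile up, intermediate C should gather behind it, and target should be consumed while it forms. The top rung is the solid, which dissolves into a nearly empty solution at a steady rate and, since its solubility equals the charge, takes 101 s, less than the window of 150 s.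

The four chemical lifetimes up to target add to 148 s, and this sum is the transit time, the mean wait of a dissolved molecule between starting material and target. On Friday's it nearly equals the window, and a molecule dissolving in the middle of the feed arrives on average at 198 s, later than the end. Target on Friday's should therefore be a real share of the charge, with much of the charge still upstream.

Cooling stretches each chemical rung by its activation energy, and the reckoning goes best in powers of ten. The transit time becomes 25.2 min on Monday's, 6.27 h on Sunday's and 151 h on Thursday's. Its excess over the window is then 1.00, 2.18 and 3.56 powers of ten. This reckoning commits to Friday's in the lead, a trace on Monday's, and nothing measurable on Sunday's or Thursday's, and by hand it goes no further than that order.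

The forecast named Friday's, with 20% on Friday's, 0.09% on Monday's, and <0.001% and <0.001% on Sunday's and Thursday's, holding that “its yield collapses as the product of those constants”.

The simulation gives Friday's as leader, with target at 19.8% on Friday's, 0.0963% on Monday's, 0% on Sunday's and 0% on Thursday's. On Friday's, where the transit time of 148 s about equals the window, the end finds 41.2% as intermediate B and 22.8% as intermediate C, with target and over-reaction product together at 35.1%. On Monday's the transit time of 25.2 min is ten times the window, target stands at 0.0963% after 2.50 min, and once the clock has run to about that transit time, at 25.0 min, target stands at 26.6%.

The numbers are those of an exercise; the rest is arithmetic.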